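**Retrosynthetic overview**
- Target ⇒ its bis(O-benzyl) ether (global hydrogenolysis last).
- C3–CH2Ar bond ⇒ trans-selective enolate alkylation of the (R)-β-(arylmethyl)-γ-butyrolactone with O-benzylvanillyl bromide; C3 is relayed from C4.
- Lactone O1–C5 bond (key disconnection) ⇒ enantioselective, desymmetrizing Baeyer–Villiger oxygen insertion into a prochiral 3-(arylmethyl)cyclobutanone; this sets C4.
- Cyclobutanone ⇒ dichloroketene [2+2] with O-benzyl methoxyeugenol, then dechlorination.
- Ring order: four-membered carbocycle first, then expansion to the five-membered lactone; both arene rings are bought.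

Assumption: both mirror-image forms of catalyst A (step 3) are equally accessible, and the form that gives the (R)-lactone is used; the sense of induction is fixed in a small test run by chiral HPLC and optical rotation.

Catalyst A is a C2-symmetric, confined chiral imidodiphosphoric acid, [(ArO)2P(=O)]2NH, in which each (ArO)2 unit is a 3,3'-bis(2,4,6-triethylphenyl)-1,1'-bi-2-naphthol.

**Step 1**
Reactants: 1 4-allyl-2,6-dimethoxyphenol (methoxyeugenol)
Product: 2 5-allyl-2-(benzyloxy)-1,3-dimethoxybenzene
Conditions: BnBr (1.1 equiv), K2CO3 (1.5 equiv), DMF, 60 °C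
Reagents that add atoms: benzyl bromide, BrCc1ccccc1
Why: Williamson ether synthesis on the phenoxide; the allyl group does not isomerize under carbonate base, and no stereocentre is involved.

**Step 2**
Reactants: 2 5-allyl-2-(benzyloxy)-1,3-dimethoxybenzene
Product: 4 3-[4-(benzyloxy)-3,5-dimethoxybenzyl]cyclobutan-1-one, via dichlorocyclobutanone 3 (not isolated)
Conditions: Cl3CCOCl (2 equiv), Zn–Cu couple (3 equiv), Et2O/DME, 0 °C → rt; then AcOH, Zn dust (5 equiv), same flask, rt → 40 °C
Reagents that add atoms: trichloroacetyl chloride, ClC(=O)C(Cl)(Cl)Cl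
Why: Ketene–alkene [2+2] cycloaddition of in situ dichloroketene puts C=O on the terminal alkene carbon and CCl2 on the internal one, and zinc/acetic acid then reduces both C–Cl bonds; product 4 has a mirror plane, so the racemic centre of 3 does not matter.

**Step 3**
Reactants: 4 3-[4-(benzyloxy)-3,5-dimethoxybenzyl]cyclobutan-1-one
Product: 6 (R)-4-[4-(benzyloxy)-3,5-dimethoxybenzyl]dihydrofuran-2(3H)-one, via Criegee perhydrate 5 (not isolated)
Conditions: catalyst A (5 mol%), 35% aq. H2O2 (1.5 equiv), CHCl3, −40 °C, 24–48 h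
Reagents that add atoms: hydrogen peroxide, OO
Why: Proposed new method: a desymmetrizing Baeyer–Villiger oxidation catalysed by a confined imidodiphosphoric acid, whose P–OH activates the ketone while the neighbouring P=O binds H2O2, so that the Criegee perhydrate 5 forms and rearranges inside a narrow chiral pocket with the arylmethyl tail pointing out; the pocket fixes which of the two enantiotopic ring CH2 groups lies antiperiplanar to the O–O bond and migrates to oxygen, which forms the O1–C5 bond and sets C4 as (R); the closest known reaction types are the chiral phosphoric acid/H2O2 Baeyer–Villiger desymmetrization of 3-arylcyclobutanones (open catalysts give only modest selectivity with flexible 3-benzyl groups) and confined imidodiphosphoric acid/H2O2 oxygen transfer to sulfides.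

**Step 4**
Reactants: 7 [4-(benzyloxy)-3-methoxyphenyl]methanol (O-benzylvanillyl alcohol)
Product: 8 1-(benzyloxy)-4-(bromomethyl)-2-methoxybenzene
Conditions: PBr3 (0.4 equiv), Et2O, 0 °C, 1 h; used crude at once
Reagents that add atoms: phosphorus tribromide, BrP(Br)Br
Why: Bromination of an electron-rich benzylic alcohol through its phosphite ester (SN2 by bromide); no stereocentre is involved.

**Step 5**
Reactants: 6 (R)-4-[4-(benzyloxy)-3,5-dimethoxybenzyl]dihydrofuran-2(3H)-one; 8 1-(benzyloxy)-4-(bromomethyl)-2-methoxybenzene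
Product: 10 (3R,4R)-3-[4-(benzyloxy)-3-methoxybenzyl]-4-[4-(benzyloxy)-3,5-dimethoxybenzyl]dihydrofuran-2(3H)-one, via lithium enolate 9 (not isolated)
Conditions: LiN(SiMe3)2 (1.05 equiv), THF, −78 °C, 45 min; then 8 (1.1 equiv), DMPU (2 equiv), −78 → −30 °C
Reagents that add atoms: none
Why: Lactone enolate alkylation (SN2) occurs on the face anti to the C4 arylmethyl group, giving the 3,4-trans product (also the thermodynamic isomer), so (4R) is relayed to (3R).

**Step 6**
Reactants: 10 (3R,4R)-3-[4-(benzyloxy)-3-methoxybenzyl]-4-[4-(benzyloxy)-3,5-dimethoxybenzyl]dihydrofuran-2(3H)-one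
Product: 11 (3R,4R)-3-(4-hydroxy-3-methoxybenzyl)-4-(4-hydroxy-3,5-dimethoxybenzyl)dihydrofuran-2(3H)-one (target)
Conditions: H2 (1 atm), 10% Pd/C, EtOAc/EtOH, rt
Reagents that add atoms: none
Why: Hydrogenolysis of both aryl benzyl ethers under neutral conditions; the lactone, the aryl methyl ethers and both stereocentres are untouched (no base, so C3 does not epimerize).

**Compound list**
1 | 4-allyl-2,6-dimethoxyphenol (methoxyeugenol) | C=CCc1cc(OC)c(O)c(OC)c1 | starting material
2 | 5-allyl-2-(benzyloxy)-1,3-dimethoxybenzene | C=CCc1cc(OC)c(OCc2ccccc2)c(OC)c1 | intermediate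
3 | 2,2-dichloro-3-[4-(benzyloxy)-3,5-dimethoxybenzyl]cyclobutan-1-one (racemic, not isolated) | O=C1CC(Cc2cc(OC)c(OCc3ccccc3)c(OC)c2)C1(Cl)Cl | intermediate
4 | 3-[4-(benzyloxy)-3,5-dimethoxybenzyl]cyclobutan-1-one (achiral) | O=C1CC(Cc2cc(OC)c(OCc3ccccc3)c(OC)c2)C1 | intermediate
5 | 1-hydroperoxy-3-[4-(benzyloxy)-3,5-dimethoxybenzyl]cyclobutan-1-ol (Criegee perhydrate, cis/trans, not isolated) | OOC1(O)CC(Cc2cc(OC)c(OCc3ccccc3)c(OC)c2)C1 | intermediate
6 | (R)-4-[4-(benzyloxy)-3,5-dimethoxybenzyl]dihydrofuran-2(3H)-one | O=C1C[C@@H](Cc2cc(OC)c(OCc3ccccc3)c(OC)c2)CO1 | intermediate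
7 | [4-(benzyloxy)-3-methoxyphenyl]methanol | COc1cc(CO)ccc1OCc1ccccc1 | starting material
8 | 1-(benzyloxy)-4-(bromomethyl)-2-methoxybenzene | COc1cc(CBr)ccc1OCc1ccccc1 | intermediate
9 | lithium enolate of 6, (4R) configuration unchanged (not isolated) | [Li+].[O-]C1=C[C@@H](Cc2cc(OC)c(OCc3ccccc3)c(OC)c2)CO1 | intermediate
10 | (3R,4R)-3-[4-(benzyloxy)-3-methoxybenzyl]-4-[4-(benzyloxy)-3,5-dimethoxybenzyl]dihydrofuran-2(3H)-one (3,4-trans) | COc1cc(C[C@H]2C(=O)OC[C@@H]2Cc2cc(OC)c(OCc3ccccc3)c(OC)c2)ccc1OCc1ccccc1 | intermediate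
11 | (3R,4R)-3-(4-hydroxy-3-methoxybenzyl)-4-(4-hydroxy-3,5-dimethoxybenzyl)dihydrofuran-2(3H)-one (3,4-trans) | COc1cc(C[C@H]2C(=O)OC[C@@H]2Cc2cc(OC)c(O)c(OC)c2)ccc1O | target

**Step count**
Total steps: 6. Longest linear sequence: 5 (steps 1, 2, 3, 5, 6); step 4 is a one-step side branch.

**Three steps most likely to fail**

Step 3 (the proposed new Baeyer–Villiger desymmetrization; risk of low turnover or low enantioselectivity). The fallback uses known chemistry, sets out from 4 and comes back at 6. Cyclobutanone 4 is deprotonated enantioselectively with lithium bis[(S)-1-phenylethyl]amide (or its mirror image, whichever gives the R product) in THF at −100 °C with Me3SiCl present as an internal quench. This gives the (R)-silyl enol ether F2. Ozonolysis (O3, CH2Cl2/MeOH, −78 °C), reduction with NaBH4 and acidic work-up (aq. HCl) cleave the enol C=C bond to an acid and a primary alcohol, which close to lactone 6.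

Step 2 (one-flask cycloaddition and dechlorination; risk of arene acylation by excess acid chloride or incomplete dechlorination). The fallback sets out from 2 and comes back at 4. Alkene 2 is treated with N,N-dimethylacetamide, Tf2O and 2,4,6-collidine in 1,2-dichloroethane at reflux, a keteniminium [2+2] cycloaddition that gives the cyclobutaniminium triflate F1 with no chlorine to remove. Hydrolysis with aqueous NaHCO3 gives 4.

Step 5 (risk of double alkylation or decomposition of the labile bromide 8). The fallback sets out from 6 and comes back at 11. Enolate 9 (LiN(SiMe3)2, THF, −78 °C) is added to commercial 4-(benzyloxy)-3-methoxybenzaldehyde (COc1cc(C=O)ccc1OCc1ccccc1) in an aldol reaction anti to the C4 substituent. This gives the 3,4-trans aldol adduct F3 as a mixture of carbinol epimers. Hydrogenolysis (H2, 10% Pd/C, catalytic HClO4, AcOH/EtOAc, rt) removes the benzylic hydroxyl and both benzyl ethers in one operation and gives 11 directly.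

**Further compounds**
F1 | step 2 | N-{3-[4-(benzyloxy)-3,5-dimethoxybenzyl]cyclobutylidene}-N-methylmethanaminium trifluoromethanesulfonate | C[N+](C)=C1CC(Cc2cc(OC)c(OCc3ccccc3)c(OC)c2)C1.[O-]S(=O)(=O)C(F)(F)F
F2 | step 3 | (R)-{3-[4-(benzyloxy)-3,5-dimethoxybenzyl]cyclobut-1-en-1-yl}oxy(trimethyl)silane | C[Si](C)(C)OC1=C[C@H](Cc2cc(OC)c(OCc3ccccc3)c(OC)c2)C1
F3 | step 5 | (3S,4R)-3-{[4-(benzyloxy)-3-methoxyphenyl](hydroxy)methyl}-4-[4-(benzyloxy)-3,5-dimethoxybenzyl]dihydrofuran-2(3H)-one (3,4-trans, carbinol epimers) | COc1cc(C(O)[C@H]2C(=O)OC[C@@H]2Cc2cc(OC)c(OCc3ccccc3)c(OC)c2)ccc1OCc1ccccc1
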